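Remark on the chemistry: the target has no stereocentre. The tetrahydropyranyl acetals 13, 17 and 18, the cascade intermediate 9 and the diketone 24 are racemic, and their stereocentres are removed later in the route.

## The problem

Target 25 is a flavonol: a 4H-chromen-4-one (rings A and C) with a 3-hydroxy-4-methoxyphenyl ring B at C2 and a free hydroxyl at C3. It has no stereocentre, so the difficulty is entirely positional. Ring A (C4a, C5, C6, C7, C8, C8a) carries a substituent on every carbon: oxygen at C5, C7 and C8a, prenyl groups at C6 and C8, and the acyl carbon C4 at C4a. Only the C7 oxygen is methylated, and it lies between the two prenyl groups; the C5 oxygen must end as a free chelated phenol and the C8a oxygen as the pyranone ether. Electrophilic prenylation and partial methylation of a 1,3,5-trioxygenated benzene give mixtures of C- and O-alkylated and of mono- and bis-prenylated products, so they cannot be trusted for this pattern. The two trisubstituted alkenes exclude hydrogenolysis, peracids, dioxiranes, halonium sources and hot strong acid, which would add a neighbouring phenol across the double bond to give a dimethylchroman. The 3-hydroxypyranone degrades in aerated base, so the free hydroxyls should be unveiled last and under mild acid. The feature that makes the key step possible is the strict alternation O, C, O, C, O, C around ring A. A two-carbon ynol ether can deliver C7 and C8 with their methoxy and prenyl groups, and a four-carbon vinylketene can deliver C8a, C4a, C5 and C6. Because ring A is mirror-symmetric about the C7···C4a axis, either oxygen ortho to C4a can close ring C and give the same flavonol.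

## Retrosynthesis

**Ring C, bond O1–C2.** Target 25 is opened at O1–C2 to the o-hydroxyaryl 1,3-diketone 24, in which the C3 oxygen, the C5 oxygen and the ring B phenol are MOM ethers. The neighbouring options are weaker. Oxidative closure of a chalcone with alkaline H2O2 is diverted towards aurones by a C5 substituent, and hydroxylation of a finished flavone at C3 would meet the prenyl alkenes. Carrying the C3 oxygen in from the start avoids both. The forward step must dehydrate and remove three acetals in one mild acid treatment that leaves the prenyl groups alone. No regiochemical demand arises, because the two phenols flanking C4a become equivalent once the C5 acetal is lost.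

**Bond C2–C3.** Diketone 24 is traced to aryl ester 23 by a Baker–Venkataraman acyl shift, and 23 to phenol ketone 19 and acid 22. Delivering the aroyl group intramolecularly is preferred to an intermolecular Claisen condensation on a hindered, α-oxygenated ketone, where O-acylation would compete. Acid 22 comes from isovanillic acid 20 through the doubly alkylated ester 21. The forward reaction needs a base that forms the enolate without cleaving the ester.

**Bond C4–C4a.** Ketone 19 arises by removal of a tetrahydropyranyl group from 18, which is cut at C4–C4a into aryllithium 17 and Weinreb amide 16. Friedel–Crafts acylation is excluded by the acid-sensitive prenyl groups, and halogen–metal exchange would first require halogenating an electron-rich arene that carries two alkenes. Direct deprotonation is the clean option: in arene 13 the C4a hydrogen is the only aromatic hydrogen and sits between two acetal oxygens. One of these is a THP ether and the other a MOM ether, so that later only the C8a oxygen is released. Arene 13 is the THP ether of phenol 12, and amide 16 comes from methyl glycolate 14 through ester 15.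

**Ring A, bonds C8a–C8, C7–C6 and C8a–C4a.** Phenol 12 is disconnected into cyclobutenone 7 and ynol ether 4. This cut replaces three separate substitution problems on a preformed benzene by one thermal union of two small, distillable fragments, and the place of every substituent follows from their connectivity. The forward reaction must be regioselective in the ketene–alkyne cycloaddition and must tolerate an enol MOM ether and two alkenes. A neutral, metal-free pericyclic cascade meets both demands.

**The two fragments.** Cyclobutenone 7 is the MOM enol ether of the vinylogous acid 6, which is the hydrolysis product of methoxycyclobutenone 5. Compound 5 is the [2+2] adduct of the same alkyne 4 with the two-carbon ketene unit supplied by acetyl chloride and Et3N. One alkyne therefore serves as both partners of the key step. Alkyne 4 is cut at its propargylic bond into chloroacetal 1, the source of sodium methoxyacetylide 3, and prenyl bromide 2.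

## Roads not taken

**Alternative 1:** Biomimetic fold of a linear chain.
- **Cut:** C4a–C5 of ring A and O1–C2 of ring C, both traced to the acyclic ester A1.
- **Forward key step:** Mg(OMe)2 in methanol would let the C4a carbanion of A1 attack the C5 ester in a Claisen cyclisation that aromatises to ring A. Acidification with acetic acid would then let a new phenol add to the aryl ketone, giving flavonol ether A2, two MOM groups away from 25.
- **Merits:** Both rings form in one flask, magnesium chelation templates the fold, and ring A needs no protecting group because its C5 and C8a oxygens start as carbonyls. In endgame economy this road is better than the chosen one.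
- **Weak points:** A1 has three acidic C–H sites and four electrophilic carbonyls, so aldol and pyranone-forming modes compete with the wanted Claisen closure. Its enol ether must keep the E geometry that presents the ester to C4a. Building the chain needs repeated acylations with C- versus O-selectivity problems, on intermediates unlikely to survive purification.
- **Comparison:** The chosen plan gives up the two-ring cascade. In return, every bond of ring A is made by a pericyclic step whose regiochemistry is fixed by connectivity, and all intermediates are stable and characterisable.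

**Alternative 2:** Parham-type closure of ring C.
- **Cut:** C4–C4a.
- **Forward key step:** Iodophenol A3 would be added to arylpropiolate A4 to give the Z aryloxycinnamate A5. Iodine–magnesium exchange with i-PrMgCl·LiCl would then generate an arylmagnesium at C4a, which attacks the ester and closes ring C as flavone A6.
- **Merits:** The closure runs at low temperature without acid, tolerates MOM ethers and prenyl groups, and is regiochemically unambiguous. As a ring C closure it is shorter and probably cleaner than the esterification, acyl shift and cyclodehydration used here.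
- **Weak points:** A6 lacks the C3 hydroxyl. Installing it on a chromone with two electron-rich alkenes excludes dioxirane chemistry and leaves a risky lithiation–borylation–oxidation. A3 is itself a hexasubstituted ring A, so the central problem is untouched, and iodinating such a prenylated phenol invites iodoetherification. The Z-selective oxa-Michael addition of a di-ortho-substituted phenol is also uncertain.
- **Comparison:** The chosen plan brings the C3 oxygen in with amide 16 and, through phenol 12, solves the ring A problem that this alternative assumes solved.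

**Alternative 3:** Fluorine as latent oxygen.
- **Cut:** O1–C8a.
- **Forward key step:** Difluoroaryl diketone A8, built from 3,5-difluoroanisole A7, would be treated with K2CO3 in DMF. The enolate oxygen displaces one ortho fluorine and closes ring C as the 5-fluoro flavonol ether A9. The C5 fluorine must later be exchanged for oxygen.
- **Merits:** The arene is commercial, fluorine acidifies the ring C–H bonds for lithiation, the C7 methoxy is present from the start, and the symmetry of A8 makes either fluorine a valid leaving group. Each of its steps has closer precedent than the key step chosen here, and its ring closure is probably the more reliable of the two.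
- **Weak points:** The most acidic site of A7 is the one between the fluorines, the future C4a. Prenylation at C6 and C8 therefore needs a blocking group or an awkward order of events. The second substitution on A9 must expel fluoride from a ring that carries a methoxy and two alkyl donors and is activated only by the peri carbonyl. That calls for hot alkoxide or hydroxide, which also attacks C2 of chromones and opens ring C.
- **Comparison:** The chosen plan has all three ring A oxygens in place from the moment the ring is formed and needs no late C–F to C–O exchange.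

Key step: step 5

## Route

Step 1
Reactants: 1 2-chloro-1,1-dimethoxyethane (chloroacetaldehyde dimethyl acetal); 2 1-bromo-3-methylbut-2-ene (prenyl bromide)
Product: 4 1-methoxy-5-methylhex-4-en-1-yne, via sodium methoxyacetylide 3 (not isolated)
Conditions: NaNH2 (3.0 equiv), liq. NH3, −33 °C; then 2, Et2O, −33 °C → rt
Reagents that add atoms: none
Why: Two eliminations (loss of methanol, then of HCl) and a deprotonation convert the chloroacetal into sodium methoxyacetylide 3, which is alkylated in the same flask at the unhindered CH2 terminus of the primary allylic bromide (SN2 alkylation of an alkoxyacetylide); keeping NaNH2 at three equivalents leaves no amide to isomerise the skipped enyne.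

Step 2
Reactants: 4 1-methoxy-5-methylhex-4-en-1-yne
Product: 5 3-methoxy-2-(3-methylbut-2-en-1-yl)cyclobut-2-en-1-one
Conditions: AcCl (1.5 equiv, slow addition), Et3N (1.6 equiv), Et2O, 0 °C → rt
Reagents that add atoms: acetyl chloride, CC(=O)Cl
Why: Ketene generated in the flask by dehydrochlorination of acetyl chloride adds to the ynol ether in a regioselective [2+2] cycloaddition, the alkyne carbon remote from oxygen bonding to the ketene carbonyl carbon; the isolated prenyl alkene does not react with unactivated ketene.

Step 3
Reactants: 5 3-methoxy-2-(3-methylbut-2-en-1-yl)cyclobut-2-en-1-one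
Product: 6 3-hydroxy-2-(3-methylbut-2-en-1-yl)cyclobut-2-en-1-one (enol form of 2-prenylcyclobutane-1,3-dione)
Conditions: 1 M aq. HCl, THF, 0 °C → rt
Reagents that add atoms: water, O
Why: Acid hydrolysis of a vinylogous ester (conjugate addition of water, loss of methanol) gives the strongly acidic enol of the 1,3-dione; dilute acid at this temperature does not hydrate the trisubstituted alkene.

Step 4
Reactants: 6 3-hydroxy-2-(3-methylbut-2-en-1-yl)cyclobut-2-en-1-one
Product: 7 3-(methoxymethoxy)-2-(3-methylbut-2-en-1-yl)cyclobut-2-en-1-one
Conditions: MOMCl, i-Pr2NEt, CH2Cl2, 0 °C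
Reagents that add atoms: chloromethyl methyl ether, COCCl
Why: O-Alkylation of the vinylogous acid by a hard electrophile under amine base; the two oxygens are equivalent, and C-alkylation at the already substituted C2 is disfavoured.

Step 5
Reactants: 7 3-(methoxymethoxy)-2-(3-methylbut-2-en-1-yl)cyclobut-2-en-1-one; 4 1-methoxy-5-methylhex-4-en-1-yne
Product: 12 3-methoxy-5-(methoxymethoxy)-2,4-bis(3-methylbut-2-en-1-yl)phenol, via vinylketene 8 (not isolated), via 4-vinylcyclobutenone 9 (not isolated), via dienylketene 10 (not isolated), via cyclohexadienone 11 (not isolated)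
Conditions: 4 (2.0 equiv), PhMe, sealed tube, 80 → 120 °C
Reagents that add atoms: none
Why: Heating opens 7 by a conrotatory 4π-electrocyclic ring opening to vinylketene 8. The ketene C=C of 8 and the electron-rich alkyne 4 then join in a [2+2] cycloaddition to give 4-vinylcyclobutenone 9; the polarity of the partners makes the prenyl-bearing alkyne carbon, the nucleophilic end of the ynol ether, bond to the ketene carbonyl carbon. A second 4π opening turns 9 into dienylketene 10, which closes ring A by a thermal disrotatory 6π-electrocyclisation between the ketene carbon and the terminal CH2 to give dienone 11, and tautomerisation gives phenol 12. The closest known reaction type is the Danheiser benzannulation of cyclobutenones with alkoxy- and siloxyalkynes, including alkynes that carry an allylic chain on the carbon remote from oxygen. No stereocentre remains, since the quaternary carbon of 9 is destroyed in the second ring opening. The only selectivity needed is regiochemical, and the ketene–ynol ether polarity secures it: the ring then reads OH, prenyl, OMe, prenyl, OMOM, H. Excess alkyne keeps the vinylketene from being intercepted by the product phenol, and the neutral, metal-free medium leaves the enol MOM ether and both alkenes untouched. The 3-alkoxy group makes 7 a vinylogous ester and should raise the temperature of the first ring opening, which is why the reaction is taken up to 120 °C in a sealed tube.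

Step 6
Reactants: 12 3-methoxy-5-(methoxymethoxy)-2,4-bis(3-methylbut-2-en-1-yl)phenol
Product: 13 2-[3-methoxy-5-(methoxymethoxy)-2,4-bis(3-methylbut-2-en-1-yl)phenoxy]oxane (racemic)
Conditions: 3,4-dihydro-2H-pyran, PPTS (cat.), CH2Cl2, rt
Reagents that add atoms: 3,4-dihydro-2H-pyran, C1=COCCC1
Why: Acid-catalysed addition of the phenol to the enol ether (THP protection) under a buffer mild enough for the aryl MOM ether and the prenyl groups; the THP acetal is chosen because it directs lithiation and can later be removed beside MOM ethers, and its racemic acetal centre disappears in step 10.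

Step 7
Reactants: 14 methyl 2-hydroxyacetate (methyl glycolate)
Product: 15 methyl 2-(methoxymethoxy)acetate
Conditions: MOMCl, i-Pr2NEt, CH2Cl2, 0 °C → rt
Reagents that add atoms: chloromethyl methyl ether, COCCl
Why: Standard MOM protection of a primary alcohol under amine base.

Step 8
Reactants: 15 methyl 2-(methoxymethoxy)acetate
Product: 16 N-methoxy-2-(methoxymethoxy)-N-methylacetamide
Conditions: MeNH(OMe)·HCl (1.5 equiv), i-PrMgCl (3.0 equiv), THF, −20 °C
Reagents that add atoms: N,O-dimethylhydroxylamine hydrochloride, CNOC.Cl
Why: Direct aminolysis of the methyl ester by the chloromagnesium amide of N,O-dimethylhydroxylamine (Weinreb amide formation); the acetal is inert to the Grignard base at this temperature.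

Step 9
Reactants: 13 2-[3-methoxy-5-(methoxymethoxy)-2,4-bis(3-methylbut-2-en-1-yl)phenoxy]oxane; 16 N-methoxy-2-(methoxymethoxy)-N-methylacetamide
Product: 18 2-(methoxymethoxy)-1-[4-methoxy-2-(methoxymethoxy)-3,5-bis(3-methylbut-2-en-1-yl)-6-(oxan-2-yloxy)phenyl]ethan-1-one (racemic), via aryllithium 17 (not isolated)
Conditions: n-BuLi (1.15 equiv), TMEDA, THF, 0 °C; then 16, −78 → 0 °C; aq. NH4Cl
Reagents that add atoms: none
Why: Directed ortho-metalation: the only aromatic hydrogen of 13 lies between two acetal-type oxygen directing groups, so n-BuLi gives aryllithium 17 at the future C4a, and acylation by the Weinreb amide stops at the ketone.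

Step 10
Reactants: 18 2-(methoxymethoxy)-1-[4-methoxy-2-(methoxymethoxy)-3,5-bis(3-methylbut-2-en-1-yl)-6-(oxan-2-yloxy)phenyl]ethan-1-one
Product: 19 1-[2-hydroxy-4-methoxy-6-(methoxymethoxy)-3,5-bis(3-methylbut-2-en-1-yl)phenyl]-2-(methoxymethoxy)ethan-1-one
Conditions: PPTS (0.2 equiv), MeOH, 40 °C
Reagents that add atoms: none
Why: Acid-catalysed transacetalisation in methanol cleaves a THP acetal far faster than aryl or alkyl MOM ethers, so only the C8a phenol is released, and it is then hydrogen-bonded to the ketone.

Step 11
Reactants: 20 3-hydroxy-4-methoxybenzoic acid (isovanillic acid)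
Product: 21 methoxymethyl 4-methoxy-3-(methoxymethoxy)benzoate
Conditions: MOMCl (2.5 equiv), i-Pr2NEt, CH2Cl2, 0 °C → rt
Reagents that add atoms: chloromethyl methyl ether, COCCl
Why: Exhaustive alkylation of the phenol and the carboxylate with MOMCl; the MOM ester is a throwaway group removed in the next step.

Step 12
Reactants: 21 methoxymethyl 4-methoxy-3-(methoxymethoxy)benzoate
Product: 22 4-methoxy-3-(methoxymethoxy)benzoic acid
Conditions: LiOH·H2O, THF/MeOH/H2O, rt; then 1 M HCl to pH 4, 0 °C
Reagents that add atoms: lithium hydroxide, [Li+].[OH-]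
Why: Saponification of the acyloxymethyl ester; the aryl MOM ether is stable to base and to brief cold acidification.

Step 13
Reactants: 19 1-[2-hydroxy-4-methoxy-6-(methoxymethoxy)-3,5-bis(3-methylbut-2-en-1-yl)phenyl]-2-(methoxymethoxy)ethan-1-one; 22 4-methoxy-3-(methoxymethoxy)benzoic acid
Product: 23 5-methoxy-3-(methoxymethoxy)-2-[(methoxymethoxy)acetyl]-4,6-bis(3-methylbut-2-en-1-yl)phenyl 4-methoxy-3-(methoxymethoxy)benzoate
Conditions: EDC·HCl, DMAP, CH2Cl2, 0 °C → rt
Reagents that add atoms: none
Why: Steglich esterification: the carbodiimide-activated acid is passed by DMAP to the chelated phenol under neutral conditions that keep every MOM ether and avoid an acid chloride.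

Step 14
Reactants: 23 5-methoxy-3-(methoxymethoxy)-2-[(methoxymethoxy)acetyl]-4,6-bis(3-methylbut-2-en-1-yl)phenyl 4-methoxy-3-(methoxymethoxy)benzoate
Product: 24 1-[2-hydroxy-4-methoxy-6-(methoxymethoxy)-3,5-bis(3-methylbut-2-en-1-yl)phenyl]-2-(methoxymethoxy)-3-[4-methoxy-3-(methoxymethoxy)phenyl]propane-1,3-dione (racemic at C2, enolisable)
Conditions: LiN(SiMe3)2 (3 equiv), THF, −78 → 0 °C; aq. NH4Cl
Reagents that add atoms: none
Why: Baker–Venkataraman rearrangement: the ketone enolate attacks the neighbouring aryl ester through a six-membered transition state and the aroyl group moves from oxygen to carbon, as established for α-alkoxy o-acyloxyaryl ketones; the non-nucleophilic amide base cannot cleave the ester, and the C2 centre is lost in step 15.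

Step 15
Reactants: 24 1-[2-hydroxy-4-methoxy-6-(methoxymethoxy)-3,5-bis(3-methylbut-2-en-1-yl)phenyl]-2-(methoxymethoxy)-3-[4-methoxy-3-(methoxymethoxy)phenyl]propane-1,3-dione
Product: 25 3,5-dihydroxy-2-(3-hydroxy-4-methoxyphenyl)-7-methoxy-6,8-bis(3-methylbut-2-en-1-yl)-4H-chromen-4-one
Conditions: 3 M aq. HCl, MeOH, 50 °C
Reagents that add atoms: none
Why: Methanolic acid cleaves the three MOM acetals and drives cyclodehydration of the o-hydroxyaryl 1,3-diketone (6-exo-trig addition of the phenol to the aroyl carbonyl, then loss of water) to the 3-hydroxyflavone. Once the C5 acetal is gone the two phenols flanking C4a are equivalent, so only one flavonol can form, and the chelated C5 hydroxyl has little tendency to add to the C6 prenyl group under these conditions.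

## Compound list

1 | 2-chloro-1,1-dimethoxyethane (chloroacetaldehyde dimethyl acetal) | COC(CCl)OC | starting material
2 | 1-bromo-3-methylbut-2-ene (prenyl bromide) | CC(C)=CCBr | starting material
3 | sodium methoxyethynide (sodium methoxyacetylide) | [Na+].[C-]#COC | intermediate (not isolated)
4 | 1-methoxy-5-methylhex-4-en-1-yne | COC#CCC=C(C)C | intermediate
5 | 3-methoxy-2-(3-methylbut-2-en-1-yl)cyclobut-2-en-1-one | COC1=C(CC=C(C)C)C(=O)C1 | intermediate
6 | 3-hydroxy-2-(3-methylbut-2-en-1-yl)cyclobut-2-en-1-one | OC1=C(CC=C(C)C)C(=O)C1 | intermediate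
7 | 3-(methoxymethoxy)-2-(3-methylbut-2-en-1-yl)cyclobut-2-en-1-one | COCOC1=C(CC=C(C)C)C(=O)C1 | intermediate
8 | 3-(methoxymethoxy)-2-(3-methylbut-2-en-1-yl)buta-1,3-dien-1-one (vinylketene) | C=C(OCOC)C(CC=C(C)C)=C=O | intermediate (not isolated)
9 | 3-methoxy-4-[1-(methoxymethoxy)ethenyl]-2,4-bis(3-methylbut-2-en-1-yl)cyclobut-2-en-1-one (racemic) | O=C1C(CC=C(C)C)=C(OC)C1(CC=C(C)C)C(=C)OCOC | intermediate (not isolated)
10 | (3E)-3-methoxy-5-(methoxymethoxy)-2,4-bis(3-methylbut-2-en-1-yl)hexa-1,3,5-trien-1-one (dienylketene) | O=C=C(CC=C(C)C)/C(OC)=C(/CC=C(C)C)C(=C)OCOC | intermediate (not isolated)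
11 | 3-methoxy-5-(methoxymethoxy)-2,4-bis(3-methylbut-2-en-1-yl)cyclohexa-2,4-dien-1-one | O=C1CC(OCOC)=C(CC=C(C)C)C(OC)=C1CC=C(C)C | intermediate (not isolated)
12 | 3-methoxy-5-(methoxymethoxy)-2,4-bis(3-methylbut-2-en-1-yl)phenol | COCOc1cc(O)c(CC=C(C)C)c(OC)c1CC=C(C)C | intermediate
13 | 2-[3-methoxy-5-(methoxymethoxy)-2,4-bis(3-methylbut-2-en-1-yl)phenoxy]oxane (racemic) | COCOc1cc(OC2CCCCO2)c(CC=C(C)C)c(OC)c1CC=C(C)C | intermediate
14 | methyl 2-hydroxyacetate (methyl glycolate) | COC(=O)CO | starting material
15 | methyl 2-(methoxymethoxy)acetate | COCOCC(=O)OC | intermediate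
16 | N-methoxy-2-(methoxymethoxy)-N-methylacetamide | COCOCC(=O)N(C)OC | intermediate
17 | [4-methoxy-2-(methoxymethoxy)-3,5-bis(3-methylbut-2-en-1-yl)-6-(oxan-2-yloxy)phenyl]lithium (racemic) | [Li]c1c(OCOC)c(CC=C(C)C)c(OC)c(CC=C(C)C)c1OC1CCCCO1 | intermediate (not isolated)
18 | 2-(methoxymethoxy)-1-[4-methoxy-2-(methoxymethoxy)-3,5-bis(3-methylbut-2-en-1-yl)-6-(oxan-2-yloxy)phenyl]ethan-1-one (racemic) | COCOCC(=O)c1c(OCOC)c(CC=C(C)C)c(OC)c(CC=C(C)C)c1OC1CCCCO1 | intermediate
19 | 1-[2-hydroxy-4-methoxy-6-(methoxymethoxy)-3,5-bis(3-methylbut-2-en-1-yl)phenyl]-2-(methoxymethoxy)ethan-1-one | COCOCC(=O)c1c(OCOC)c(CC=C(C)C)c(OC)c(CC=C(C)C)c1O | intermediate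
20 | 3-hydroxy-4-methoxybenzoic acid (isovanillic acid) | COc1ccc(C(=O)O)cc1O | starting material
21 | methoxymethyl 4-methoxy-3-(methoxymethoxy)benzoate | COCOC(=O)c1ccc(OC)c(OCOC)c1 | intermediate
22 | 4-methoxy-3-(methoxymethoxy)benzoic acid | COCOc1cc(C(=O)O)ccc1OC | intermediate
23 | 5-methoxy-3-(methoxymethoxy)-2-[(methoxymethoxy)acetyl]-4,6-bis(3-methylbut-2-en-1-yl)phenyl 4-methoxy-3-(methoxymethoxy)benzoate | COCOCC(=O)c1c(OCOC)c(CC=C(C)C)c(OC)c(CC=C(C)C)c1OC(=O)c1ccc(OC)c(OCOC)c1 | intermediate
24 | 1-[2-hydroxy-4-methoxy-6-(methoxymethoxy)-3,5-bis(3-methylbut-2-en-1-yl)phenyl]-2-(methoxymethoxy)-3-[4-methoxy-3-(methoxymethoxy)phenyl]propane-1,3-dione (racemic) | COCOC(C(=O)c1ccc(OC)c(OCOC)c1)C(=O)c1c(O)c(CC=C(C)C)c(OC)c(CC=C(C)C)c1OCOC | intermediate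
25 | 3,5-dihydroxy-2-(3-hydroxy-4-methoxyphenyl)-7-methoxy-6,8-bis(3-methylbut-2-en-1-yl)-4H-chromen-4-one | COc1ccc(-c2oc3c(CC=C(C)C)c(OC)c(CC=C(C)C)c(O)c3c(=O)c2O)cc1O | target

## Step count and least certain steps

Total step count: 15. Longest linear sequence: 11 steps (steps 1, 2, 3, 4, 5, 6, 9, 10, 13, 14, 15). Steps 7 and 8 give the amide 16 and steps 11 and 12 give the acid 22.

**Step 5 (key step).**
- **Risk:** The first ring opening of the push–pull cyclobutenone 7 may be slow. At the temperature it needs, ynol ether 4 may be lost through prototropic isomerisation of its skipped enyne before it can trap vinylketene 8. Sluggish trapping would also let 8 dimerise or acylate the product phenol.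
- **Fallback:** The methoxyalkyne is replaced by a more nucleophilic siloxyalkyne, at the price of a late O-methylation. The fallback sets out from prenyl bromide 2 and cyclobutenone 7 and returns at 13.
  - CuCl-catalysed coupling of 2 with ethynylmagnesium bromide would give 5-methylhex-4-en-1-yne F1.
  - Lithiation with n-BuLi, oxidation of the acetylide with LiOOt-Bu to the lithium ynolate and silylation with TIPSCl would give triisopropyl[(5-methylhex-4-en-1-yn-1-yl)oxy]silane F2.
  - Benzannulation of F2 with 7 in toluene at 80–110 °C would give 5-(methoxymethoxy)-2,4-bis(3-methylbut-2-en-1-yl)-3-[(triisopropylsilyl)oxy]phenol F3.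
  - THP protection as in step 6 would give 2-[5-(methoxymethoxy)-2,4-bis(3-methylbut-2-en-1-yl)-3-[(triisopropylsilyl)oxy]phenoxy]oxane F4.
  - TBAF would release 3-(methoxymethoxy)-2,6-bis(3-methylbut-2-en-1-yl)-5-(oxan-2-yloxy)phenol F5, and MeI with K2CO3 in acetone would convert it into 13.

**Step 2.**
- **Risk:** Unsubstituted ketene may dimerise, or acetyl chloride may acylate the ynol ether directly, faster than the wanted cycloaddition takes place.
- **Fallback:** Setting out from 4, dichloroketene (from Cl3CCOCl and Zn(Cu) in Et2O) is a far better ketenophile partner and would give 4,4-dichloro-3-methoxy-2-(3-methylbut-2-en-1-yl)cyclobut-2-en-1-one F6. Reductive dechlorination with Zn in AcOH/TMEDA returns to 5.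

**Step 9.**
- **Risk:** Deprotonation at a benzylic and allylic CH2 of a prenyl group may compete with ring metalation. The congested aryllithium 17 may also take the α-proton of amide 16 instead of adding to it.
- **Fallback:** An electrophilic substitution directed by the free phenol replaces the lithiation. The fallback sets out from 12 and returns at 19, so it also bypasses steps 6 and 10.
  - Magnesium-mediated ortho-formylation (MgCl2, Et3N, paraformaldehyde, MeCN, reflux) would give 2-hydroxy-4-methoxy-6-(methoxymethoxy)-3,5-bis(3-methylbut-2-en-1-yl)benzaldehyde F7.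
  - Addition of excess (methoxymethoxy)methyllithium, made from tributyl[(methoxymethoxy)methyl]stannane and n-BuLi, would give 1-[2-hydroxy-4-methoxy-6-(methoxymethoxy)-3,5-bis(3-methylbut-2-en-1-yl)phenyl]-2-(methoxymethoxy)ethan-1-ol F8.
  - Oxidation of the benzylic alcohol with MnO2 would give 19.

**Step 13.**
- **Risk:** Acylation of the di-ortho-substituted, hydrogen-bonded phenol may be incomplete, and the activated acid may rearrange to an N-acylurea.
- **Fallback:** The ester is skipped. Setting out from 19 and 22, acid 22 and carbonyldiimidazole would give (1H-imidazol-1-yl)[4-methoxy-3-(methoxymethoxy)phenyl]methanone F9. The phenoxide–enolate dianion of 19, formed with LiN(SiMe3)2 (3 equiv) in THF at −78 °C, would be C-acylated by F9 to give 24 directly.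

**Step 15.**
- **Risk:** The C5 hydroxyl may add to the C6 prenyl alkene under acid, or HCl or methanol may add to the alkenes, while dehydration to the pyranone is still incomplete.
- **Fallback:** Ring closure and deprotection are separated, and protic acid is avoided in the deprotection. Setting out from 24, catalytic PPTS in toluene at 80 °C over 4 Å molecular sieves would give 7-methoxy-3,5-bis(methoxymethoxy)-2-[4-methoxy-3-(methoxymethoxy)phenyl]-6,8-bis(3-methylbut-2-en-1-yl)-4H-chromen-4-one F10. The three MOM groups would then be removed with ZnBr2 and n-PrSH in CH2Cl2 at 0 °C to reach 25.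

## Further compounds

F1 | step 5 | 5-methylhex-4-en-1-yne | C#CCC=C(C)C
F2 | step 5 | triisopropyl[(5-methylhex-4-en-1-yn-1-yl)oxy]silane | CC(C)=CCC#CO[Si](C(C)C)(C(C)C)C(C)C
F3 | step 5 | 5-(methoxymethoxy)-2,4-bis(3-methylbut-2-en-1-yl)-3-[(triisopropylsilyl)oxy]phenol | COCOc1cc(O)c(CC=C(C)C)c(O[Si](C(C)C)(C(C)C)C(C)C)c1CC=C(C)C
F4 | step 5 | 2-[5-(methoxymethoxy)-2,4-bis(3-methylbut-2-en-1-yl)-3-[(triisopropylsilyl)oxy]phenoxy]oxane (racemic) | COCOc1cc(OC2CCCCO2)c(CC=C(C)C)c(O[Si](C(C)C)(C(C)C)C(C)C)c1CC=C(C)C
F5 | step 5 | 3-(methoxymethoxy)-2,6-bis(3-methylbut-2-en-1-yl)-5-(oxan-2-yloxy)phenol (racemic) | COCOc1cc(OC2CCCCO2)c(CC=C(C)C)c(O)c1CC=C(C)C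
F6 | step 2 | 4,4-dichloro-3-methoxy-2-(3-methylbut-2-en-1-yl)cyclobut-2-en-1-one | COC1=C(CC=C(C)C)C(=O)C1(Cl)Cl
F7 | step 9 | 2-hydroxy-4-methoxy-6-(methoxymethoxy)-3,5-bis(3-methylbut-2-en-1-yl)benzaldehyde | COCOc1c(C=O)c(O)c(CC=C(C)C)c(OC)c1CC=C(C)C
F8 | step 9 | 1-[2-hydroxy-4-methoxy-6-(methoxymethoxy)-3,5-bis(3-methylbut-2-en-1-yl)phenyl]-2-(methoxymethoxy)ethan-1-ol (racemic) | COCOCC(O)c1c(OCOC)c(CC=C(C)C)c(OC)c(CC=C(C)C)c1O
F9 | step 13 | (1H-imidazol-1-yl)[4-methoxy-3-(methoxymethoxy)phenyl]methanone | COCOc1cc(C(=O)n2ccnc2)ccc1OC
F10 | step 15 | 7-methoxy-3,5-bis(methoxymethoxy)-2-[4-methoxy-3-(methoxymethoxy)phenyl]-6,8-bis(3-methylbut-2-en-1-yl)-4H-chromen-4-one | COCOc1c(-c2ccc(OC)c(OCOC)c2)oc2c(CC=C(C)C)c(OC)c(CC=C(C)C)c(OCOC)c2c1=O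
A1 | alternative 1 | methyl (2E)-3-methoxy-8-(methoxymethoxy)-9-[4-methoxy-3-(methoxymethoxy)phenyl]-2,4-bis(3-methylbut-2-en-1-yl)-5,7,9-trioxonon-2-enoate | COC(=O)/C(CC=C(C)C)=C(/OC)C(CC=C(C)C)C(=O)CC(=O)C(OCOC)C(=O)c1ccc(OC)c(OCOC)c1
A2 | alternative 1 | 5-hydroxy-7-methoxy-3-(methoxymethoxy)-2-[4-methoxy-3-(methoxymethoxy)phenyl]-6,8-bis(3-methylbut-2-en-1-yl)-4H-chromen-4-one | COCOc1c(-c2ccc(OC)c(OCOC)c2)oc2c(CC=C(C)C)c(OC)c(CC=C(C)C)c(O)c2c1=O
A3 | alternative 2 | 2-iodo-5-methoxy-3-(methoxymethoxy)-4,6-bis(3-methylbut-2-en-1-yl)phenol | COCOc1c(I)c(O)c(CC=C(C)C)c(OC)c1CC=C(C)C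
A4 | alternative 2 | methyl 3-[4-methoxy-3-(methoxymethoxy)phenyl]prop-2-ynoate | COC(=O)C#Cc1ccc(OC)c(OCOC)c1
A5 | alternative 2 | methyl (2Z)-3-[2-iodo-5-methoxy-3-(methoxymethoxy)-4,6-bis(3-methylbut-2-en-1-yl)phenoxy]-3-[4-methoxy-3-(methoxymethoxy)phenyl]prop-2-enoate | COC(=O)/C=C(\Oc1c(I)c(OCOC)c(CC=C(C)C)c(OC)c1CC=C(C)C)c1ccc(OC)c(OCOC)c1
A6 | alternative 2 | 7-methoxy-5-(methoxymethoxy)-2-[4-methoxy-3-(methoxymethoxy)phenyl]-6,8-bis(3-methylbut-2-en-1-yl)-4H-chromen-4-one | O=c1cc(-c2ccc(OC)c(OCOC)c2)oc2c(CC=C(C)C)c(OC)c(CC=C(C)C)c(OCOC)c12
A7 | alternative 3 | 1,3-difluoro-5-methoxybenzene (3,5-difluoroanisole) | COc1cc(F)cc(F)c1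
A8 | alternative 3 | 1-[2,6-difluoro-4-methoxy-3,5-bis(3-methylbut-2-en-1-yl)phenyl]-2-(methoxymethoxy)-3-[4-methoxy-3-(methoxymethoxy)phenyl]propane-1,3-dione | COCOC(C(=O)c1ccc(OC)c(OCOC)c1)C(=O)c1c(F)c(CC=C(C)C)c(OC)c(CC=C(C)C)c1F
A9 | alternative 3 | 5-fluoro-7-methoxy-3-(methoxymethoxy)-2-[4-methoxy-3-(methoxymethoxy)phenyl]-6,8-bis(3-methylbut-2-en-1-yl)-4H-chromen-4-one | COCOc1c(-c2ccc(OC)c(OCOC)c2)oc2c(CC=C(C)C)c(OC)c(CC=C(C)C)c(F)c2c1=O
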